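(The earlier runs and the new flask were generated by integration from invented constants; noise was put on by code.)

Turnovers can be counted. Three flasks stopped at one time are to be foretold from two earlier runs.

| setting | east | west | birch | alder | oak |
|---|---|---|---|---|---|
| electrophile | 0.22 M | 0.22 M | 0.22 M | 0.22 M | 0.22 M |
| nucleophile | 1.5 equiv | 4.6 equiv | 2.00 equiv | 1.00 equiv | 4.00 equiv |
| remark | run made earlier | run made earlier |  |  |  |
| time |  |  | 2.0 min | 2.0 min | 2.0 min |

| run | time / s | electrophile / % | product / % |
|---|---|---|---|
| east | 10.0 | 95 | 4 |
| east | 20.0 | 94 | 7 |
| east | 30.0 | 90 | 12 |
| east | 50.0 | 84 | 17 |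
| east | 80.0 | 79 | 22 |
| east | 90.0 | 77 | 24 |
| east | 120 | 73 | 26 |
| west | 10.0 | 87 | 12 |
| west | 20.0 | 78 | 22 |
| west | 30.0 | 74 | 33 |
| west | 50.0 | 60 | 46 |
| west | 80.0 | 48 | 54 |
| west | 90.0 | 45 | 58 |
| west | 120 | 34 | 64 |

(scatter of a reading: 1.5 percentage points)

1. part of the electrophile that has reacted at the end, birch
2. part of the electrophile that has reacted at the end, alder
3. part of the electrophile that has reacted at the end, oak
4. what raising the equivalents of nucleophile from its lowest to its highest value here does to the part of the electrophile that has reacted (changes below 5 percentage points count as none) (it falls / it rises / no change)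

- the numbers in the tables scatter by 1.5 percentage points (one standard deviation)

Let B be the equivalents of nucleophile and x the fraction of the charged electrophile that has reacted. For a rate first order in each partner, ln[(B − x)/(B(1 − x))]/(B − 1) should depend on time and not on B. The electrophile columns test this row by row. At 30.0 s this quantity reads 0.0727 in east and 0.0675 in west. At 120 s it reads 0.233 and 0.257. The west-to-east ratios are 0.928 and 1.10, although the equivalents stand at a ratio of 3.07.

From that row to the last of east, the quantity changes by a factor of 3.20, less than the factor of 4.00 on time, so the count, as read, slows. The new flasks stop at 2.0 min, the time of the last row, so no extrapolation in time is needed. The mean of that row, 0.245, is the turnover count.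

Inverting it gives this reckoning's own figures: 35.7% for birch, 19.7% for alder and 59.1% for oak.

The forecast used a rounder count, 0.24, taken from the last time, “which was measured directly”. Its figures are 35%, 19% and 58%, with oak slightly lower than in this reckoning, and on raising the equivalents its answer is: it rises.

The flasks give 35.6%, 19.4% and 59.6%, and on raising the equivalents the answer is: it rises, by 40 percentage points.

    nucleophile + acid set free ⇌ protonated nucleophile, settled at all times (K = 230 /M)
    nucleophile ⇌ dormant form (K = 0.410, k = 0.0140 /s)
    electrophile + nucleophile ⇌ acid set free + product (K = 3.00, k = 0.0140 /M/s)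
    nucleophile + acid set free ⇌ idle adduct, settled at all times (K = 3.60 /M)

Birch's result inverts to a count of 0.244, beside 0.245. Carried to a neighbour flask, birch with 5.00 equiv of nucleophile, the count gives 67.5%, and that flask stands at 68.3%. The main reason for oak's figure is its equivalents of nucleophile: with that difference taken away, oak's 59.6% becomes 19.4%.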